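Ring A (C1, C5, C6, C7, C8, C9, C10) bears oxygen at C8 and methyl groups on C5 and C10, the substitution pattern of a cyclohept-4-enone, and is therefore cut at C9–C10. In one operation the tertiary C5 hydroxyl adds across the C8≡C9 alkyne and the resulting 2-methylene-5-propenyltetrahydrofuran undergoes a [3,3] shift: C9–C10 forms, C5–O breaks, ring A closes as the C8 ketone, and the C5 configuration is relayed to C10. The precursor is an acyclic tertiary (E)-propenyl carbinol with ethynyl and silyloxyethyl groups on C7 and an allyloxy spectator on C6, which afterwards carries C2–C4 to C1 by a [2,3]-Wittig shift.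

Key step: step 9

Remark on numbering: ring A = C1, C5, C6, C7, C8, C9, C10. C2–C4 is the chain on C1 (C2 angelate, C4 acetate). C11–C13 are the lactone carbons (C12 carbonyl, C13 methylene). C14 is the methyl on C10 and C15 the methyl on C5. α is the face of ring A that carries C11 (on C7) and O (on C8); β is the face of C14. The target is 1S,2S,7R,8R,10R, with a cis lactone and the C1 chain α, trans to C14.
Remark on the chemistry: (E)-1-bromopropene is taken as the commercial single isomer.

Step 1
Reactants: 1 3-[(tert-butyldimethylsilyl)oxy]propanal; 2 ethynyltrimethylsilane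
Product: 4 rac-5-[(tert-butyldimethylsilyl)oxy]-1-(trimethylsilyl)pent-1-yn-3-ol, via lithium (trimethylsilyl)acetylide 3 (not isolated)
Conditions: 2, n-BuLi, THF, −78 °C; then 1; NH4Cl aq
Reagents that add atoms: none
Why: 1,2-Addition of a lithium acetylide to an aldehyde builds the C7–C8 bond, and the carbinol centre is left racemic because step 2 erases it.

Step 2
Reactants: 4 rac-5-[(tert-butyldimethylsilyl)oxy]-1-(trimethylsilyl)pent-1-yn-3-ol
Product: 5 5-[(tert-butyldimethylsilyl)oxy]-1-(trimethylsilyl)pent-1-yn-3-one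
Conditions: MnO2 (excess), CH2Cl2, rt
Reagents that add atoms: none
Why: MnO2 oxidises the activated propargylic alcohol to the ynone under neutral conditions (propargylic alcohol oxidation), so the β-silyloxy group is not eliminated.

Step 3
Reactants: 5 5-[(tert-butyldimethylsilyl)oxy]-1-(trimethylsilyl)pent-1-yn-3-one
Product: 7 (S)-5-[(tert-butyldimethylsilyl)oxy]pent-1-yn-3-ol, via (S)-C-silyl alkynol 6 (not isolated)
Conditions: Ru[(S,S)-TsDPEN](p-cymene) (1 mol %), i-PrOH, rt; then K2CO3 (cat.), MeOH, rt
Reagents that add atoms: none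
Why: Noyori asymmetric transfer hydrogenation of an alkynyl ketone, in which the base-free (S,S)-catalyst tells the alkynyl from the alkyl flank and should give the S carbinol, is followed in the same flask by carbonate-catalysed methanolysis that removes only the carbon-bound silyl group.

Step 4
Reactants: 7 (S)-5-[(tert-butyldimethylsilyl)oxy]pent-1-yn-3-ol
Product: 8 (S)-5-[(tert-butyldimethylsilyl)oxy]pent-1-yn-3-yl methanesulfonate
Conditions: MsCl, Et3N, CH2Cl2, −78 → 0 °C
Reagents that add atoms: methanesulfonyl chloride, CS(=O)(=O)Cl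
Why: Sulfonylation at oxygen leaves the stereocentre untouched and provides the leaving group for step 5.

Step 5
Reactants: 8 (S)-5-[(tert-butyldimethylsilyl)oxy]pent-1-yn-3-yl methanesulfonate; 9 methacrolein
Product: 11 (3R,4R)-6-[(tert-butyldimethylsilyl)oxy]-4-ethynyl-2-methylhex-1-en-3-ol (C6–OH and C7 arm anti), via (M)-allenylzinc 10 (not isolated)
Conditions: Pd(OAc)2 (5 mol %), PPh3 (5 mol %), Et2Zn (3 equiv), THF, −78 → −20 °C; NH4Cl aq
Reagents that add atoms: none
Why: Marshall propargylation: zerovalent palladium displaces the mesylate in an anti SN2′ sense, Et2Zn transmetalates to allenylzinc 10, and its cyclic SE2′ addition to the aldehyde gives the anti homopropargylic alcohol, so that C7 forms with net inversion of the mesylate centre and C6 follows from the anti-selective cyclic array, which the α-branched enal favours.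

Step 6
Reactants: 11 (3R,4R)-6-[(tert-butyldimethylsilyl)oxy]-4-ethynyl-2-methylhex-1-en-3-ol
Product: 12 (3R,4R)-6-[(tert-butyldimethylsilyl)oxy]-4-ethynyl-3-hydroxyhexan-2-one
Conditions: O3, CH2Cl2, −78 °C (stopped when 11 is consumed); then Me2S
Reagents that add atoms: ozone, [O-][O+]=O
Why: Ozonolysis cleaves the electron-rich 1,1-disubstituted alkene much faster than the terminal alkyne and unmasks the C5 methyl ketone.

Step 7
Reactants: 12 (3R,4R)-6-[(tert-butyldimethylsilyl)oxy]-4-ethynyl-3-hydroxyhexan-2-one; 13 (E)-1-bromopropene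
Product: 16 (2E,4R,5R,6R)-8-[(tert-butyldimethylsilyl)oxy]-6-ethynyl-4-methyloct-2-ene-4,5-diol, via (E)-propenyllithium 14 (not isolated), via (E)-propenylmagnesium bromide 15 (not isolated)
Conditions: 13 (4 equiv), t-BuLi (8 equiv), Et2O, −78 °C; MgBr2·OEt2; then 12, THF, −78 → 0 °C; NH4Cl aq
Reagents that add atoms: none
Why: Bromine–lithium exchange and transmetalation keep the E geometry, and the Grignard reagent, after deprotonating O–H and the alkyne C–H, adds to the five-membered magnesium chelate of the C6 alkoxide and the C5 carbonyl from the side of C6–H, away from the C7 branch (Cram chelate control), which sets the tertiary C5 centre.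

Step 8
Reactants: 16 (2E,4R,5R,6R)-8-[(tert-butyldimethylsilyl)oxy]-6-ethynyl-4-methyloct-2-ene-4,5-diol; 17 allyl bromide
Product: 18 (2E,4R,5R,6R)-5-(allyloxy)-8-[(tert-butyldimethylsilyl)oxy]-6-ethynyl-4-methyloct-2-en-4-ol
Conditions: NaH (1.1 equiv), 17, Bu4NI (cat.), THF–DMF, 0 °C
Reagents that add atoms: none
Why: Williamson etherification: the secondary C6 alkoxide is alkylated by the reactive allyl bromide while the more hindered tertiary C5 hydroxyl, needed free in step 9, stays untouched.

Step 9
Reactants: 18 (2E,4R,5R,6R)-5-(allyloxy)-8-[(tert-butyldimethylsilyl)oxy]-6-ethynyl-4-methyloct-2-en-4-ol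
Product: 20 (2S,3R,6R)-3-(allyloxy)-2-{2-[(tert-butyldimethylsilyl)oxy]ethyl}-4,6-dimethylcyclohept-4-en-1-one (C6–O and C7 arm α, C14 β), via 2-methylenetetrahydrofuran 19 (not isolated)
Conditions: Ag2CO3 (10 mol %), PhMe, 80 °C, dark; filter (Celite); propylene oxide (acid scavenger), 185 °C, sealed silylated tube
Reagents that add atoms: none
Why: Monovalent silver activates the terminal alkyne and the C5 hydroxyl adds 5-exo-dig (O to C8) to give the exocyclic enol ether 19, an allyl vinyl ether C9=C8–O–C5–C1=C10 held in a five-membered ring, and heating drives the Claisen [3,3] shift that forms C9–C10, breaks C5–O and releases the C8 carbonyl. The closest known reaction type is the tandem 5-exo-dig cyclisation–Claisen ring enlargement of 4-alkyn-1-ols that carry an alkenyl carbinol, run here with a neutral silver catalyst instead of an alkoxide base because 20 is a β-alkoxy ketone whose C7, α to the carbonyl, would epimerise or trigger elimination under base. Ring A closes by enlargement from five to seven members through a bridged chair-like array shaped like an 8-oxabicyclo[3.2.1]octane, the only array that leaves a cis C1=C5 alkene in the ring. C10 is the one new stereocentre: bonding is suprafacial on C5–C1–C10 and C6 must end cis to C10, so the C5 configuration together with the E geometry of the propenyl group fixes 10R, while C6 and C7 are not touched. The step needs exo regiochemistry in the cyclisation, secured by the terminal alkyne and the four-atom O-to-C8 tether, and survival of the exocyclic enol ether, secured by acid-free glass and the epoxide scavenger. The cost is that the C6 and C7 substituents lie on the concave side of the bridged array, which slows the shift and is the main risk of the route.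

Step 10
Reactants: 20 (2S,3R,6R)-3-(allyloxy)-2-{2-[(tert-butyldimethylsilyl)oxy]ethyl}-4,6-dimethylcyclohept-4-en-1-one
Product: 21 (1R,2R,3R,6R)-3-(allyloxy)-2-{2-[(tert-butyldimethylsilyl)oxy]ethyl}-4,6-dimethylcyclohept-4-en-1-ol (C6–O, C7 arm and C8–OH all α)
Conditions: LiBH(s-Bu)3, THF, −78 °C; then NaOH, H2O2, 0 °C
Reagents that add atoms: none
Why: The bulky trialkylborohydride should attack the C8 carbonyl from the β face, opposite the C7 arm and the C6 ether, so that the hydroxyl ends α and cis to the arm (diastereoselective reduction of a 2-substituted cycloalkanone), and at −78 °C neither C7 epimerisation nor β-elimination should intervene.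

Step 11
Reactants: 21 (1R,2R,3R,6R)-3-(allyloxy)-2-{2-[(tert-butyldimethylsilyl)oxy]ethyl}-4,6-dimethylcyclohept-4-en-1-ol
Product: 22 (1R,2S,5S,6R)-2-{2-[(tert-butyldimethylsilyl)oxy]ethyl}-5-[(1S)-1-hydroxyprop-2-en-1-yl]-4,6-dimethylcyclohept-3-en-1-ol
Conditions: n-BuLi (3 equiv), THF, −78 → −30 °C; NH4Cl aq added cold
Reagents that add atoms: none
Why: [2,3]-Wittig rearrangement: after O–H deprotonation n-BuLi lithiates the less substituted allyl CH2, the five-membered envelope moves this carbon suprafacially from the α C6–O to the α face of C1 while the alkene shifts to C5=C6, which fixes 1S and the alkene position without any choice of hydrogen donor, and the vinyl group is expected to sit exo on the envelope as in the syn-selective shifts of Z-configured allylic ethers, which gives 2S.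

Step 12
Reactants: 22 (1R,2S,5S,6R)-2-{2-[(tert-butyldimethylsilyl)oxy]ethyl}-5-[(1S)-1-hydroxyprop-2-en-1-yl]-4,6-dimethylcyclohept-3-en-1-ol
Product: 23 (1R,2S,5S,6R)-2-{2-[(tert-butyldimethylsilyl)oxy]ethyl}-5-[(1S)-1,3-dihydroxypropyl]-4,6-dimethylcyclohept-3-en-1-ol
Conditions: 9-BBN (4 equiv), THF, 0 °C → rt; then NaOH, H2O2
Reagents that add atoms: hydrogen peroxide, OO
Why: Hydroboration–oxidation: 9-BBN places boron on the terminal C4 of the monosubstituted vinyl group and ignores the hindered trisubstituted C5=C6 alkene.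

Step 13
Reactants: 23 (1R,2S,5S,6R)-2-{2-[(tert-butyldimethylsilyl)oxy]ethyl}-5-[(1S)-1,3-dihydroxypropyl]-4,6-dimethylcyclohept-3-en-1-ol
Product: 24 (1R,2S,5S,6R)-2-{2-[(tert-butyldimethylsilyl)oxy]ethyl}-5-[(4S)-2,2-dimethyl-1,3-dioxan-4-yl]-4,6-dimethylcyclohept-3-en-1-ol
Conditions: Me2C(OMe)2, PPTS (cat.), CH2Cl2, rt
Reagents that add atoms: 2,2-dimethoxypropane, COC(C)(C)OC
Why: Acid-catalysed transacetalisation closes the six-membered 1,3-dioxane on the C2/C4 diol, whereas C8–OH has no partner hydroxyl within reach.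

Step 14
Reactants: 24 (1R,2S,5S,6R)-2-{2-[(tert-butyldimethylsilyl)oxy]ethyl}-5-[(4S)-2,2-dimethyl-1,3-dioxan-4-yl]-4,6-dimethylcyclohept-3-en-1-ol
Product: 25 (1R,2S,5S,6R)-5-[(4S)-2,2-dimethyl-1,3-dioxan-4-yl]-2-(2-hydroxyethyl)-4,6-dimethylcyclohept-3-en-1-ol
Conditions: Bu4NF, THF, rt
Reagents that add atoms: none
Why: Fluoride-induced desilylation frees the primary C12 alcohol and does not touch the acetonide or the alkene.

Step 15
Reactants: 25 (1R,2S,5S,6R)-5-[(4S)-2,2-dimethyl-1,3-dioxan-4-yl]-2-(2-hydroxyethyl)-4,6-dimethylcyclohept-3-en-1-ol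
Product: 27 cis-fused γ-lactone (C7–C11H2–C12(=O)–O–C8, fusion on the α face) carrying the C2/C4 acetonide chain on C1, via lactol 26 (not isolated)
Conditions: TEMPO (20 mol %), PhI(OAc)2 (2.5 equiv), CH2Cl2, rt
Reagents that add atoms: none
Why: Oxoammonium oxidation takes the primary C12 alcohol to the aldehyde, which closes on the cis C8–OH to lactol 26 and is oxidised on to the lactone (oxidative lactonisation of a 1,4-diol).

Step 16
Reactants: 27 cis-fused γ-lactone carrying the C2/C4 acetonide chain
Product: 30 α-methylene-γ-lactone (C11=C13) carrying the C2/C4 acetonide chain, via Mannich base 28 (not isolated), via ammonium iodide 29 (not isolated)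
Conditions: LiN(i-Pr)2, THF, −78 °C; CH2=NMe2+ I−, −78 °C → rt; then MeI, MeOH, rt; then NaHCO3 aq, CH2Cl2
Reagents that add atoms: N,N-dimethylmethyleneiminium iodide (Eschenmoser's salt), C=[N+](C)C.[I-]
Why: Mannich aminomethylation of the lactone enolate followed by quaternisation and β-elimination installs C13, and it is placed here because the lactone is the only enolisable carbonyl at this stage.

Step 17
Reactants: 30 α-methylene-γ-lactone carrying the C2/C4 acetonide chain
Product: 31 α-methylene-γ-lactone 2,4-diol ((2S)-1,3-dihydroxypropyl chain on C1)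
Conditions: AcOH–THF–H2O, 40 °C
Reagents that add atoms: none
Why: Mild acetal hydrolysis frees the 1,3-diol under conditions that the α-methylene lactone and the C5=C6 alkene tolerate.

Step 18
Reactants: 31 α-methylene-γ-lactone 2,4-diol
Product: 32 C4 monoacetate with free (2S)-hydroxyl
Conditions: AcCl (1.05 equiv), 2,4,6-collidine, CH2Cl2, −78 °C
Reagents that add atoms: acetyl chloride, CC(=O)Cl
Why: Kinetic acylation with a hindered pyridine base strongly prefers the primary C4 hydroxyl over the secondary C2 hydroxyl flanked by ring A.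

Step 19
Reactants: 32 C4 monoacetate with free (2S)-hydroxyl; 33 angelic acid
Product: 35 target CNP0163960.1 (1S,2S,7R,8R,10R; Z angelate), via mixed anhydride 34 (not isolated)
Conditions: 33, 2,4,6-Cl3C6H2COCl, Et3N, PhMe, rt, filter; then 32, PhMe, 80 °C
Reagents that add atoms: none
Why: Yamaguchi esterification through the mixed anhydride, run without a nucleophilic catalyst and without free amine, acylates C2–OH at the less hindered angeloyl carbonyl with retention at C2 and should keep the Z geometry of the angelate.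

Compound list
1 | 3-[(tert-butyldimethylsilyl)oxy]propanal | O=CCCO[Si](C)(C)C(C)(C)C | starting material
2 | ethynyltrimethylsilane | C#C[Si](C)(C)C | starting material
3 | lithium (trimethylsilyl)acetylide | [Li]C#C[Si](C)(C)C | intermediate
4 | rac-5-[(tert-butyldimethylsilyl)oxy]-1-(trimethylsilyl)pent-1-yn-3-ol | C[Si](C)(C)C#CC(O)CCO[Si](C)(C)C(C)(C)C | intermediate
5 | 5-[(tert-butyldimethylsilyl)oxy]-1-(trimethylsilyl)pent-1-yn-3-one | C[Si](C)(C)C#CC(=O)CCO[Si](C)(C)C(C)(C)C | intermediate
6 | (S)-5-[(tert-butyldimethylsilyl)oxy]-1-(trimethylsilyl)pent-1-yn-3-ol | C[Si](C)(C)C#C[C@@H](O)CCO[Si](C)(C)C(C)(C)C | intermediate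
7 | (S)-5-[(tert-butyldimethylsilyl)oxy]pent-1-yn-3-ol | C#C[C@@H](O)CCO[Si](C)(C)C(C)(C)C | intermediate
8 | (S)-5-[(tert-butyldimethylsilyl)oxy]pent-1-yn-3-yl methanesulfonate | C#C[C@H](CCO[Si](C)(C)C(C)(C)C)OS(C)(=O)=O | intermediate
9 | methacrolein | C=C(C)C=O | starting material
10 | (M)-ethyl{5-[(tert-butyldimethylsilyl)oxy]penta-1,2-dienyl}zinc | CC[Zn]C([H])=[C@]=C([H])CCO[Si](C)(C)C(C)(C)C | intermediate
11 | (3R,4R)-6-[(tert-butyldimethylsilyl)oxy]-4-ethynyl-2-methylhex-1-en-3-ol | C#C[C@@H](CCO[Si](C)(C)C(C)(C)C)[C@@H](O)C(C)=C | intermediate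
12 | (3R,4R)-6-[(tert-butyldimethylsilyl)oxy]-4-ethynyl-3-hydroxyhexan-2-one | C#C[C@@H](CCO[Si](C)(C)C(C)(C)C)[C@@H](O)C(C)=O | intermediate
13 | (E)-1-bromopropene | C/C=C/Br | starting material
14 | (E)-propenyllithium | C/C=C/[Li] | intermediate
15 | (E)-propenylmagnesium bromide | C/C=C/[Mg]Br | intermediate
16 | (2E,4R,5R,6R)-8-[(tert-butyldimethylsilyl)oxy]-6-ethynyl-4-methyloct-2-ene-4,5-diol | C#C[C@@H](CCO[Si](C)(C)C(C)(C)C)[C@@H](O)[C@](C)(O)/C=C/C | intermediate
17 | allyl bromide | C=CCBr | starting material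
18 | (2E,4R,5R,6R)-5-(allyloxy)-8-[(tert-butyldimethylsilyl)oxy]-6-ethynyl-4-methyloct-2-en-4-ol (key-step precursor) | C#C[C@@H](CCO[Si](C)(C)C(C)(C)C)[C@@H](OCC=C)[C@](C)(O)/C=C/C | intermediate
19 | (2R,3R,4S)-3-(allyloxy)-4-{2-[(tert-butyldimethylsilyl)oxy]ethyl}-2-methyl-5-methylene-2-[(E)-prop-1-enyl]tetrahydrofuran | C=C1O[C@](C)(/C=C/C)[C@H](OCC=C)[C@@H]1CCO[Si](C)(C)C(C)(C)C | intermediate
20 | (2S,3R,6R)-3-(allyloxy)-2-{2-[(tert-butyldimethylsilyl)oxy]ethyl}-4,6-dimethylcyclohept-4-en-1-one (key-step product) | C[C@@H]1CC(=O)[C@@H](CCO[Si](C)(C)C(C)(C)C)[C@@H](OCC=C)C(C)=C1 | intermediate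
21 | (1R,2R,3R,6R)-3-(allyloxy)-2-{2-[(tert-butyldimethylsilyl)oxy]ethyl}-4,6-dimethylcyclohept-4-en-1-ol | C[C@@H]1C[C@@H](O)[C@@H](CCO[Si](C)(C)C(C)(C)C)[C@@H](OCC=C)C(C)=C1 | intermediate
22 | (1R,2S,5S,6R)-2-{2-[(tert-butyldimethylsilyl)oxy]ethyl}-5-[(1S)-1-hydroxyprop-2-en-1-yl]-4,6-dimethylcyclohept-3-en-1-ol | O[C@@H]1C[C@@H](C)[C@H]([C@H](C=C)O)C(C)=C[C@@H]1CCO[Si](C)(C)C(C)(C)C | intermediate
23 | (1R,2S,5S,6R)-2-{2-[(tert-butyldimethylsilyl)oxy]ethyl}-5-[(1S)-1,3-dihydroxypropyl]-4,6-dimethylcyclohept-3-en-1-ol | O[C@@H]1C[C@@H](C)[C@H]([C@H](CCO)O)C(C)=C[C@@H]1CCO[Si](C)(C)C(C)(C)C | intermediate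
24 | (1R,2S,5S,6R)-2-{2-[(tert-butyldimethylsilyl)oxy]ethyl}-5-[(4S)-2,2-dimethyl-1,3-dioxan-4-yl]-4,6-dimethylcyclohept-3-en-1-ol | O[C@@H]1C[C@@H](C)[C@H]([C@@H]2CCOC(C)(C)O2)C(C)=C[C@@H]1CCO[Si](C)(C)C(C)(C)C | intermediate
25 | (1R,2S,5S,6R)-5-[(4S)-2,2-dimethyl-1,3-dioxan-4-yl]-2-(2-hydroxyethyl)-4,6-dimethylcyclohept-3-en-1-ol | O[C@@H]1C[C@@H](C)[C@H]([C@@H]2CCOC(C)(C)O2)C(C)=C[C@@H]1CCO | intermediate
26 | cis-fused lactol (C12 hemiacetal, both anomers) with acetonide chain | C1C(O)O[C@@H]2C[C@@H](C)[C@H]([C@@H]3CCOC(C)(C)O3)C(C)=C[C@H]12 | intermediate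
27 | cis-fused γ-lactone with acetonide chain | C1C(=O)O[C@@H]2C[C@@H](C)[C@H]([C@@H]3CCOC(C)(C)O3)C(C)=C[C@H]12 | intermediate
28 | C11-(dimethylaminomethyl) lactone (C11 epimers) | CN(C)CC1C(=O)O[C@@H]2C[C@@H](C)[C@H]([C@@H]3CCOC(C)(C)O3)C(C)=C[C@H]12 | intermediate
29 | C11-(trimethylammoniomethyl) lactone iodide | C[N+](C)(C)CC1C(=O)O[C@@H]2C[C@@H](C)[C@H]([C@@H]3CCOC(C)(C)O3)C(C)=C[C@H]12.[I-] | intermediate
30 | α-methylene-γ-lactone with acetonide chain | C=C1C(=O)O[C@@H]2C[C@@H](C)[C@H]([C@@H]3CCOC(C)(C)O3)C(C)=C[C@H]12 | intermediate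
31 | α-methylene-γ-lactone 2,4-diol | C=C1C(=O)O[C@@H]2C[C@@H](C)[C@H]([C@H](CCO)O)C(C)=C[C@H]12 | intermediate
32 | α-methylene-γ-lactone, C4 acetate, free (2S)-hydroxyl | C=C1C(=O)O[C@@H]2C[C@@H](C)[C@H]([C@H](CCOC(C)=O)O)C(C)=C[C@H]12 | intermediate
33 | angelic acid, (Z)-2-methylbut-2-enoic acid | OC(=O)/C(C)=C\C | starting material
34 | angelic 2,4,6-trichlorobenzoic anhydride | O=C(OC(=O)/C(C)=C\C)c1c(Cl)cc(Cl)cc1Cl | intermediate
35 | CNP0163960.1 | C=C1C(=O)O[C@@H]2C[C@@H](C)[C@H]([C@H](CCOC(C)=O)OC(=O)/C(C)=C\C)C(C)=C[C@H]12 | target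

Total step count: 19. Longest linear sequence: 19 steps (1 to 35).

Steps most likely to fail

1. Step 9. The [3,3] shift may be too slow because the C6 and C7 substituents sit on the concave side of the bridged array. Two processes could then compete at the temperature needed: migration of the exocyclic double bond into the five-membered ring, and thermal loss of allyl alcohol from the β-alkoxy ketone. The fallback separates the two events. It sets out from enol ether 19, isolated after the silver step by filtration and evaporation. The shift is triggered with i-Bu3Al in CH2Cl2 from −78 °C to room temperature (aluminium-promoted reductive Claisen ring enlargement). The carbonyl is reduced by β-hydride transfer as soon as it forms, which gives the 3-(allyloxy)cyclohept-4-enol as a C8 epimer mixture F1. Dess–Martin oxidation at 0 °C, buffered with NaHCO3, returns to 20.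

2. Step 11. The vinyl group may not discriminate well between the exo and endo positions on the envelope, which would erode the configuration at C2, and a [1,2] shift may compete on warming. The fallback sets C2 by reagent control. It sets out from 22 obtained as a C2 epimer mixture. MnO2 in CH2Cl2 oxidises only the allylic C2 alcohol, giving the vinyl ketone F2. Reduction with the Me-CBS oxazaborolidine (as the single enantiomer that gives the required C2 epimer) and catecholborane in PhMe at −78 °C, with ring carbon C1 acting as the large group, should return (2S)-configured 22.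

3. Step 19. Acylation of the hindered C2 hydroxyl may be slow, and Z to E isomerisation of the activated angeloyl unit may then overtake it. The fallback builds the Z alkene on the ester. It sets out from 32, which is esterified with 2-[bis(2,2,2-trifluoroethoxy)phosphoryl]propanoic acid (EDC·HCl, cat. DMAP, CH2Cl2) to the phosphonopropionate F3. Still–Gennari olefination (KN(SiMe3)2, 18-crown-6, THF, −78 °C, then acetaldehyde) should then give 35 directly.

Further compounds
F1 | step 9 | (2R,3R,6R)-3-(allyloxy)-2-{2-[(tert-butyldimethylsilyl)oxy]ethyl}-4,6-dimethylcyclohept-4-en-1-ol, C8 epimer mixture | C[C@@H]1CC(O)[C@@H](CCO[Si](C)(C)C(C)(C)C)[C@@H](OCC=C)C(C)=C1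
F2 | step 11 | 1-[(1S,4S,5R,7R)-4-{2-[(tert-butyldimethylsilyl)oxy]ethyl}-5-hydroxy-2,7-dimethylcyclohept-2-en-1-yl]prop-2-en-1-one | O[C@@H]1C[C@@H](C)[C@H](C(=O)C=C)C(C)=C[C@@H]1CCO[Si](C)(C)C(C)(C)C
F3 | step 19 | C2 2-[bis(2,2,2-trifluoroethoxy)phosphoryl]propanoate of 32 | C=C1C(=O)O[C@@H]2C[C@@H](C)[C@H]([C@H](CCOC(C)=O)OC(=O)C(C)P(=O)(OCC(F)(F)F)OCC(F)(F)F)C(C)=C[C@H]12
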